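All constants are assumed; no experiment stands behind them.

Each target takes one open intermediate and one second intermediate, so the amounts I weigh are second intermediate against starting material.

- Thursday's: starting material 1.0 mM; partner 1.50 mM; time 4.0 min
- Tuesday's: starting material 1.0 mM; partner 2.20 mM; time 4.0 min

    open intermediate + second intermediate → target (k1 = 2950 M⁻¹ s⁻¹)
    second intermediate → decomposed reagent (k2 = 0.0379 s⁻¹)
    partner → second intermediate (k3 = 0.0420 s⁻¹)
    2 open intermediate → homo product (k4 = 1390 M⁻¹ s⁻¹)
    starting material → open intermediate (k5 = 0.0249 s⁻¹)

- in percentages every species weighs as the starting material in it: one homo product counts as two
- a doubled species enters its step squared and goes two at a time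
- run time (Thursday's): 4.0 min

1. which of these there is most of at the end, counted by the starting material in it, Thursday's (starting material / target / homo product / open intermediate)
2. which of these there is most of at the end, counted by the starting material in it, Tuesday's (starting material / target / homo product / open intermediate)
3. the largest of these amounts at the end, in percent of the starting material charged, Thursday's
4. the largest of these amounts at the end, in percent of the starting material charged, Tuesday's

I turn the question round and ask what homo product needs in order to lead target. I treat homo product as a correction: open intermediate is caught as it forms while the balance of second intermediate stays above zero, and what forms afterwards pairs with itself. Homo product then leads if that balance reaches zero before half of the starting material has turned, which is at its half-life.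

Let p, d and s be the constants of partner, of second intermediate decaying and of starting material, c the charge of starting material, and t the half-life:

t = ln(2)/s = 0.464 min

standing uncaught, per unit of partner charged: p/(p−d) · (e^(−dt) − e^(−pt)) = 0.385

removed by catching, decay allowed for: c·s/(d−s) · (e^(−st) − e^(−dt)) = 0.291 mM

Dividing the second by the first gives the break-even partner charge, the charge whose balance reaches zero exactly at that half-life:

0.756 mM

Thursday's flask holds twice that charge, and Tuesday's flask holds 2.91 times it. So I commit to target leading in both flasks, with less homo product on Tuesday's; this reckoning gives the side, not the percentage.

The forecast puts target at 83 % on Thursday's and target at 92 % on Tuesday's, because “target wins while the second intermediate lasts”.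

On Thursday's the simulation gives target at 84.0 %, with homo product at 15.1 %. On Tuesday's it gives target at 91.8 %, with homo product at 7.28 %.

A neighbour of Thursday's flask, charged with 0.60 mM of partner, stands at 0.794 of the break-even charge, below it, and there homo product leads with 52.8 % against 46.3 % of target. Between the two recipes, the partner charge is the main reason for the gap: Tuesday's flask, given Thursday's partner charge, falls from 91.8 % of target to 84.0 %.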